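**Strategy.** Each benzene ring is traced back to a 2-pyrone. In ring numbering C1 (bearing C7H2O), C2/C3 (Br), C4/C5 (OH), C6 (H), the run C1–C2–C3–C4 already exists, substituents included, as C6–C5–C4–C3 of a 3-silyloxy-4,5-dibromo-2-pyrone. Only the C5(O)–C6(H) edge is missing. A ketene bis(silyl) acetal supplies it by [4+2] addition across pyrone C3 and C6, and loss of CO2 and Me3SiOH aromatises. Applied to a symmetrical bis(pyranylmethyl) ether, one operation turns both heterocycles into both pentasubstituted arenes, forming four C–C bonds. The precursor is the bis-TBS ether of bis[(4,5-dibromo-3-hydroxy-2-oxo-2H-pyran-6-yl)methyl] ether, made from galactaric acid.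

Key step: step 8

Remark (stereochemistry): the target has no stereocentre. The four stereocentres of galactaric acid are erased in step 1, and the transient ones of the cycloadduct in step 8.

Remark (design): the enol oxygen stays acetylated until the central ether and the C5 bromine are in place. A free 3-hydroxyl would be O-alkylated during ether formation and would steer a second bromine to C6 (ipso) instead of C5. The hydrolytically labile silyl enol ether is installed last.

Remark (assumption): ketene acetal 13 is assumed not to be a stock chemical and is therefore made in step 7.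

**Step 1**
Reactants: 1 galactaric acid
Product: 3 3-acetoxy-2-oxo-2H-pyran-6-carboxylic acid, via pyridinium 3-acetoxy-2-oxo-2H-pyran-6-carboxylate 2 (not isolated)
Conditions: Ac2O, pyridine, 100 °C; evaporate; then HCl (4 M in dioxane), EtOAc, 0 °C, filter
Reagents that add atoms: acetic anhydride, CC(=O)OC(C)=O
Why: Peracetylation, δ-lactonisation of C1 onto O5 and two base-induced E1cB losses of acetic acid (the known cyclodehydration of acetylated aldaric acids to 2-pyrones) should erase all four stereocentres and leave the C2 oxygen as the 3-acetate, which then serves as the enol protecting group.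

**Step 2**
Reactants: 3 3-acetoxy-2-oxo-2H-pyran-6-carboxylic acid
Product: 4 6-(hydroxymethyl)-2-oxo-2H-pyran-3-yl acetate
Conditions: BH3·THF, THF, 0 °C to rt; aq NH4Cl
Reagents that add atoms: none
Why: Chemoselective borane reduction of a carboxylic acid proceeds through the acyloxyborane much faster than attack on the enol acetate or on the vinylogous lactone of the pyrone.

**Step 3**
Reactants: 4 6-(hydroxymethyl)-2-oxo-2H-pyran-3-yl acetate (two equivalents)
Product: 6 bis[(3-acetoxy-2-oxo-2H-pyran-6-yl)methyl] ether, via (3-acetoxy-2-oxo-2H-pyran-6-yl)methyl triflate 5 (not isolated)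
Conditions: Tf2O (0.5 equiv), 2,6-di-tert-butyl-4-methylpyridine, CH2Cl2, −78 °C (first half of 4); then second half of 4, −78 °C to rt
Reagents that add atoms: none
Why: O-alkylation of an alcohol by a primary triflate beside a hindered, non-nucleophilic pyridine is an alkoxide-free variant of the Williamson ether synthesis in which the poorly ionising pyranylmethyl triflate reacts by SN2 and the absence of alkoxide spares the pyrone ring and the transferable enol acetate.

**Step 4**
Reactants: 6 bis[(3-acetoxy-2-oxo-2H-pyran-6-yl)methyl] ether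
Product: 7 bis[(3-acetoxy-5-bromo-2-oxo-2H-pyran-6-yl)methyl] ether
Conditions: Br2, NaOAc, AcOH/Ac2O (10:1), 50 °C, dark
Reagents that add atoms: bromine, BrBr
Why: Electrophilic bromination of a 3-substituted 2-pyrone by addition–elimination at the C5=C6 enol-ester bond should select C5, because attack there gives a C6 oxocarbenium ion held by O1 whereas attack at C4 would place the charge beside the C2 carbonyl, and the acetate buffer with a little Ac2O keeps the enol masked.

**Step 5**
Reactants: 7 bis[(3-acetoxy-5-bromo-2-oxo-2H-pyran-6-yl)methyl] ether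
Product: 9 bis[(4,5-dibromo-3-hydroxy-2-oxo-2H-pyran-6-yl)methyl] ether, via bis[(5-bromo-3-hydroxy-2-oxo-2H-pyran-6-yl)methyl] ether 8 (not isolated)
Conditions: HCl (cat.), MeOH, rt; evaporate; then NBS (2.0 equiv), MeCN, 0 °C, dark
Reagents that add atoms: N-bromosuccinimide, O=C1CCC(=O)N1Br
Why: Acid-catalysed transesterification frees both enols, and enol-directed electrophilic bromination of a 3-hydroxy-2-pyrone then takes place at C4, its only open and most nucleophilic carbon, with one equivalent of NBS per ring so that ipso attack at C6 gets no reagent.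

**Step 6**
Reactants: 9 bis[(4,5-dibromo-3-hydroxy-2-oxo-2H-pyran-6-yl)methyl] ether
Product: 10 bis{[4,5-dibromo-3-(tert-butyldimethylsilyloxy)-2-oxo-2H-pyran-6-yl]methyl} ether
Conditions: TBSCl, imidazole, CH2Cl2, 0 °C to rt; neutral work-up, short plug of deactivated silica
Reagents that add atoms: tert-butyldimethylsilyl chloride, CC(C)(C)[Si](C)(C)Cl
Why: Imidazole-promoted O-silylation of an acidic enol needs no selectivity here because no other hydroxyl is present, and the sensitive silyl ether is made directly before its use.

**Step 7**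
Reactants: 11 trimethylsilyl acetate
Product: 13 ketene bis(trimethylsilyl) acetal, via lithium enolate of trimethylsilyl acetate 12 (not isolated)
Conditions: LiN(iPr)2 (commercial solution), THF, −78 °C; then Me3SiCl, −78 °C to rt; distillation
Reagents that add atoms: chlorotrimethylsilane, C[Si](C)(C)Cl
Why: Kinetic deprotonation of the silyl ester and O-silylation of its lithium enolate is the standard silyl ketene acetal synthesis, and distillation removes any C-silylated isomer.

**Step 8**
Reactants: 10 bis{[4,5-dibromo-3-(tert-butyldimethylsilyloxy)-2-oxo-2H-pyran-6-yl]methyl} ether; 13 ketene bis(trimethylsilyl) acetal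
Product: 16 bis[2,3-dibromo-4-(tert-butyldimethylsilyloxy)-5-(trimethylsilyloxy)benzyl] ether, via bis(bicyclic lactone) cycloadduct 14 (not isolated), via bis(cyclohexadiene) 15 (not isolated)
Conditions: 13 (10 equiv), toluene, sealed tube, 110 °C then 130 °C, Ar; volatiles removed in vacuo, crude 16 carried on
Reagents that add atoms: none
Why: Each dibromopyrone acts as an electron-poor diene (C3 to C6) toward the electron-rich ketene acetal in an inverse-electron-demand Diels–Alder reaction that gives the 2-oxabicyclo[2.2.2]octenone units of 14. Retro-[4+2] loss of the CO2 bridge leaves the 1,3-cyclohexadiene units of 15, and thermal 1,2-elimination of Me3SiOH from each C(OSiMe3)2–CH2 pair aromatises them, surplus 13 consuming the silanol. The closest known reaction type is the benzannulation of 2-pyrones with ketene acetals to aryl ethers by cycloaddition, decarboxylation and loss of alcohol. Both carbocycles are closed intermolecularly by the [4+2] event itself, which forms C6–C1 and C4–C5 of each ring, the two ends of the ether reacting independently. The bridgehead stereocentres of 14 are transient and vanish on aromatisation, so no stereocontrol is required. Only regiochemistry matters: the nucleophilic, unhindered CH2 terminus bonds to C6, the vinylogous acceptor end of the dienoate, which forces the acetal carbon onto C3 beside the silyloxy group and so delivers the 4,5-dioxygenation, while the two bromines lower the diene LUMO and end untouched at C2 and C3.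

**Step 9**
Reactants: 16 bis[2,3-dibromo-4-(tert-butyldimethylsilyloxy)-5-(trimethylsilyloxy)benzyl] ether
Product: 17 bis(2,3-dibromo-4,5-dihydroxybenzyl) ether
Conditions: Bu4NF/AcOH (1:1), THF, 0 °C, Ar; pH 5 buffer work-up
Reagents that add atoms: none
Why: Fluoride-induced cleavage of aryl silyl ethers is driven by Si–F bond formation, and the acetic acid protonates each phenoxide at once, which should suppress quinone methide formation from the para-hydroxybenzyl ether and air oxidation of the catechols.

**Compound list**

| No. | Name | SMILES | Role |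
|---|---|---|---|
| 1 | galactaric acid (mucic acid, meso, 2R,3S,4R,5S) | OC(=O)[C@H](O)[C@@H](O)[C@@H](O)[C@H](O)C(O)=O | starting material |
| 2 | pyridinium 3-acetoxy-2-oxo-2H-pyran-6-carboxylate | CC(=O)Oc1ccc(C(=O)[O-])oc1=O.c1cc[nH+]cc1 | intermediate (not isolated) |
| 3 | 3-acetoxy-2-oxo-2H-pyran-6-carboxylic acid | CC(=O)Oc1ccc(C(=O)O)oc1=O | intermediate |
| 4 | 6-(hydroxymethyl)-2-oxo-2H-pyran-3-yl acetate | CC(=O)Oc1ccc(CO)oc1=O | intermediate |
| 5 | (3-acetoxy-2-oxo-2H-pyran-6-yl)methyl trifluoromethanesulfonate | CC(=O)Oc1ccc(COS(=O)(=O)C(F)(F)F)oc1=O | intermediate (not isolated) |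
| 6 | bis[(3-acetoxy-2-oxo-2H-pyran-6-yl)methyl] ether | CC(=O)Oc1ccc(COCc2ccc(OC(C)=O)c(=O)o2)oc1=O | intermediate |
| 7 | bis[(3-acetoxy-5-bromo-2-oxo-2H-pyran-6-yl)methyl] ether | CC(=O)Oc1cc(Br)c(COCc2oc(=O)c(OC(C)=O)cc2Br)oc1=O | intermediate |
| 8 | bis[(5-bromo-3-hydroxy-2-oxo-2H-pyran-6-yl)methyl] ether | Oc1cc(Br)c(COCc2oc(=O)c(O)cc2Br)oc1=O | intermediate (not isolated) |
| 9 | bis[(4,5-dibromo-3-hydroxy-2-oxo-2H-pyran-6-yl)methyl] ether | Oc1c(Br)c(Br)c(COCc2oc(=O)c(O)c(Br)c2Br)oc1=O | intermediate |
| 10 | bis{[4,5-dibromo-3-(tert-butyldimethylsilyloxy)-2-oxo-2H-pyran-6-yl]methyl} ether | CC(C)(C)[Si](C)(C)Oc1c(Br)c(Br)c(COCc2oc(=O)c(O[Si](C)(C)C(C)(C)C)c(Br)c2Br)oc1=O | intermediate (key-step precursor) |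
| 11 | trimethylsilyl acetate | CC(=O)O[Si](C)(C)C | starting material |
| 12 | lithium enolate of trimethylsilyl acetate | [Li+].C=C([O-])O[Si](C)(C)C | intermediate (not isolated) |
| 13 | ketene bis(trimethylsilyl) acetal, 1,1-bis(trimethylsilyloxy)ethene | C=C(O[Si](C)(C)C)O[Si](C)(C)C | intermediate |
| 14 | bis{[5,6-dibromo-4-(tert-butyldimethylsilyloxy)-8,8-bis(trimethylsilyloxy)-3-oxo-2-oxabicyclo[2.2.2]oct-5-en-1-yl]methyl} ether (each bicycle racemic, hence meso and dl forms, drawn without configuration) | O=C1OC2(COCC34CC(O[Si](C)(C)C)(O[Si](C)(C)C)C(O[Si](C)(C)C(C)(C)C)(C(=O)O3)C(Br)=C4Br)CC(O[Si](C)(C)C)(O[Si](C)(C)C)C1(O[Si](C)(C)C(C)(C)C)C(Br)=C2Br | intermediate (not isolated) |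
| 15 | bis{[2,3-dibromo-4-(tert-butyldimethylsilyloxy)-5,5-bis(trimethylsilyloxy)cyclohexa-1,3-dien-1-yl]methyl} ether | C[Si](C)(C)OC1(O[Si](C)(C)C)CC(COCC2=C(Br)C(Br)=C(O[Si](C)(C)C(C)(C)C)C(O[Si](C)(C)C)(O[Si](C)(C)C)C2)=C(Br)C(Br)=C1O[Si](C)(C)C(C)(C)C | intermediate (not isolated) |
| 16 | bis[2,3-dibromo-4-(tert-butyldimethylsilyloxy)-5-(trimethylsilyloxy)benzyl] ether | C[Si](C)(C)Oc1cc(COCc2cc(O[Si](C)(C)C)c(O[Si](C)(C)C(C)(C)C)c(Br)c2Br)c(Br)c(Br)c1O[Si](C)(C)C(C)(C)C | intermediate (key-step product) |
| 17 | bis(2,3-dibromo-4,5-dihydroxybenzyl) ether | Oc1cc(COCc2cc(O)c(O)c(Br)c2Br)c(Br)c(Br)c1O | target |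

**Total step count:** 9. **Longest linear sequence:** 8 (steps 1–6, 8, 9). Step 7 is a one-step side branch.

**Steps most likely to fail**

**Step 8.** The donor 3-silyloxy group and the crowding at C3 may slow the cycloaddition. Several processes could then win:
- thermal O-to-C silyl migration in the ketene acetal,
- desilylation of the pyrone,
- a stepwise conjugate addition with silyl transfer,
- reaction at only one of the two rings.

The fallback changes the electronic character of the diene and sets out from 9. Acetylation (Ac2O, pyridine, CH2Cl2, 0 °C) should give bis[(3-acetoxy-4,5-dibromo-2-oxo-2H-pyran-6-yl)methyl] ether F1. Its smaller, electron-withdrawing acyloxy group lowers the LUMO and opens C3. Heating with 13 in toluene should then give bis[4-acetoxy-2,3-dibromo-5-(trimethylsilyloxy)benzyl] ether F2. Hydrazinolysis in an aprotic medium (N2H4·H2O, THF, 0 °C, then pH 5 buffer) removes the acetyl and trimethylsilyl groups, and the route is rejoined at 17.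

**Step 4.** Three things may go wrong:
- substitution of the deactivated ring may be sluggish,
- the acetate may be lost early, followed by bromination under enol control at the wrong carbon,
- the ether methylenes may be oxidised.

The fallback postpones this bromine to the arene stage and sets out from 6. Methanolysis (cat. HCl, MeOH) and NBS (one equivalent per ring) should give bis[(4-bromo-3-hydroxy-2-oxo-2H-pyran-6-yl)methyl] ether F3. Silylation (TBSCl, imidazole) gives bis{[4-bromo-3-(tert-butyldimethylsilyloxy)-2-oxo-2H-pyran-6-yl]methyl} ether F4. The same cycloaddition with 13 gives bis[3-bromo-4-(tert-butyldimethylsilyloxy)-5-(trimethylsilyloxy)benzyl] ether F5. Electrophilic aromatic bromination (NBS, MeCN, 0 °C, dark) should then enter C2, para to the C5 oxygen. This is the usual position for 3-bromo-4,5-dioxygenated benzyl systems, and C6 is shielded by the neighbouring silyloxy group. The route is rejoined at 16.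

**Step 3.** Three side processes may compete with ether formation:
- decomposition of the triflate,
- O-alkylation of a pyrone carbonyl,
- acetyl transfer from the enol to the alcohol.

The fallback forms the C–O–C unit by reduction instead of substitution and sets out from 4. Oxidation of the allylic-type alcohol (activated MnO2, CH2Cl2) should give 6-formyl-2-oxo-2H-pyran-3-yl acetate F6. Reductive homo-etherification of the aldehyde (Et3SiH, cat. Me3SiOTf, CH2Cl2, −78 to 0 °C) couples two molecules through an oxocarbenium ion that is trapped by hydride. The route is rejoined at 6.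

**Further compounds**
F1 | step 8 | bis[(3-acetoxy-4,5-dibromo-2-oxo-2H-pyran-6-yl)methyl] ether | CC(=O)Oc1c(Br)c(Br)c(COCc2oc(=O)c(OC(C)=O)c(Br)c2Br)oc1=O
F2 | step 8 | bis[4-acetoxy-2,3-dibromo-5-(trimethylsilyloxy)benzyl] ether | CC(=O)Oc1c(O[Si](C)(C)C)cc(COCc2cc(O[Si](C)(C)C)c(OC(C)=O)c(Br)c2Br)c(Br)c1Br
F3 | step 4 | bis[(4-bromo-3-hydroxy-2-oxo-2H-pyran-6-yl)methyl] ether | Oc1c(Br)cc(COCc2cc(Br)c(O)c(=O)o2)oc1=O
F4 | step 4 | bis{[4-bromo-3-(tert-butyldimethylsilyloxy)-2-oxo-2H-pyran-6-yl]methyl} ether | CC(C)(C)[Si](C)(C)Oc1c(Br)cc(COCc2cc(Br)c(O[Si](C)(C)C(C)(C)C)c(=O)o2)oc1=O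
F5 | step 4 | bis[3-bromo-4-(tert-butyldimethylsilyloxy)-5-(trimethylsilyloxy)benzyl] ether | C[Si](C)(C)Oc1cc(COCc2cc(Br)c(O[Si](C)(C)C(C)(C)C)c(O[Si](C)(C)C)c2)cc(Br)c1O[Si](C)(C)C(C)(C)C
F6 | step 3 | 6-formyl-2-oxo-2H-pyran-3-yl acetate | CC(=O)Oc1ccc(C=O)oc1=O
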